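- The pitfall in repeating this run is to expect [partner] to change the height of the single product's top, so we watch [substrate]/[single product] instead.

- east: substrate 0.20 M; partner 0.90 M; run made earlier
- flask: substrate 0.20 M; partner 0.600 M; time 80 min

east run (percent of the substrate charged)

| time / min | single product / % | substrate / % |
|---|---|---|
| 1.33 | 40.3 | 34.8 |
| 2.00 | 38.9 | 23.3 |
| 4.00 | 30.5 | 9.3 |
| 6.00 | 21.4 | 4.1 |
| 10.0 | 11.9 | 1.0 |
| 15.0 | 6.9 | 0 |

(scatter of a reading: 0.5 percentage points)

- what was read earlier has a scatter of 0.5 percentage points, one standard deviation
- a reading or a percentage of single product counts all its forms, free or not

1. the moment within 80 min at which there is most single product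
2. the amount of single product, in percent of the substrate charged, at that time
3. earliest time at which at least nineteen twentieths of that best amount are there, in min
4. latest time at which they still are, in min

- We follow one molecule of substrate: it waits a time t_S to become single product, which then waits a time t_M to react on. Both waits are taken as encounters with partner, so we let both stretch alike with [partner] and keep their ratio.
- Between 1.33 min and 2.00 min, the east substrate falls at 0.599 min⁻¹, so t_S is 1.67 min.
- We take the east top to lie near those two readings, and at a top single product neither gains nor loses. Counting substrate lost as single product made, t_S/t_M there equals [substrate]/[single product], the fork ratio (a selectivity factor), read as 0.719. So in the east run t_M is 2.32 min, longer than t_S.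
- Our reckoning for this flask keeps the fork ratio, so the top stays near the highest east reading, 40.3%. Scaling the east times by the partner charges, we place it between 2.00 min and 3.00 min.
- The forecast gave 41% at 2.6 min, from 1.5 min to 4.4 min, holding that "The yield-versus-conversion curve stays the same".
- The flask reached 40.3% at 2.86 min, and held the asked level from 1.85 min to 4.45 min; [substrate]/[single product] at that top was 0.705, close to the fork ratio. At that top partner stood at 54.3% of its charge; at 40.0 min, partner stood at 1.02% of its charge, and bis adduct at 70.2% and single product at 16.8% of the substrate charged.

    substrate + partner → single product (k = 0.880 L mol⁻¹ min⁻¹)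
    partner + single product → bis adduct (k = 0.620 L mol⁻¹ min⁻¹)
    crystals ⇌ single product, rate k3*(cs3 - [single product]) while solid is left; crystals form when [single product] > cs3 (solubility = 0.140 M, k = 46.0 min⁻¹)
    partner → decomposed reagent (k = 0.0680 min⁻¹)
    substrate + partner → other mono adduct (k = 0.120 L mol⁻¹ min⁻¹)
    partner + other mono adduct → bis adduct (k = 0.0300 L mol⁻¹ min⁻¹)

- For a neighbour flask with 0.24 M of partner, the fork ratio contains no [partner], so we expect the same height. That computed neighbour flask gives 39.8%, ending with partner at 0% of its charge and [substrate]/[single product] at 0.863, above the fork ratio.

The earlier runs and the new flask are calculated with constants of no real substance, noise included.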